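**Plan**

- Numbering: ring A is the central benzene (C1 carries the methide carbon C7, C2 carries ring D, C5 the CH2OH, C6 the alkyne); ring D is the 2,4-dihydroxyphenyl group (C1′ on C2, hydroxyls on C2′ and C4′).
- Cuts, in retrosynthetic order: the two C7–aryl bonds (quinone methide ← triaryl carbinol ← lactone carbonyl), the biaryl bond C2–C1′, the ester bond C7–O(2′), the C6–C(sp) bond, and the C5–CH2 bond.
- Enabling feature: the 2′-oxygen of ring D and C7 are linked through C2′–C1′–C2–C1, so an O–C7 ester tethers ring D to ring A, and forming C2–C1′ then closes a six-membered pyranone (C7, O, C2′, C1′, C2, C1).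
- Forward: ring A is elaborated from 2-chloro-6-hydroxybenzoic acid (C5 carbon, then C6 alkyne), the aryl ester tether is installed, and the pyranone, the only ring made, is closed by C–H arylation. Two aryllithium additions then open the lactone at C7, and acid unveils the quinone methide.
- Stereochemistry: none to set; the target has no stereocentre, and C7 carries a symmetric cyclohexadienone, so the exocyclic double bond has no geometry.

Key step: step 13

Remark: the target is taken as the open quinone methide with a free 2′-hydroxyl, as drawn; the biaryl and aryl–C7 axes are assumed to rotate freely.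

**Route**

Step 1
Reactants: 1 4-iodophenol
Product: 2 1-iodo-4-(methoxymethoxy)benzene
Conditions: NaH, MOMCl, DMF, 0 °C to rt
Reagents that add atoms: chloromethyl methyl ether, COCCl
Why: O-alkylation of the sodium phenolate with the reactive chloromethyl ether (Williamson-type MOM protection) should be clean, since no other nucleophilic site is present.

Step 2
Reactants: 2 1-iodo-4-(methoxymethoxy)benzene
Product: 3 trimethyl{[4-(methoxymethoxy)phenyl]ethynyl}silane
Conditions: ethynyltrimethylsilane, PdCl2(PPh3)2 (2 mol %), CuI (4 mol %), Et3N, THF, rt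
Reagents that add atoms: ethynyltrimethylsilane, C#C[Si](C)(C)C
Why: Sonogashira coupling of an aryl iodide with a terminal alkyne proceeds at room temperature, and the silyl cap prevents double coupling.

Step 3
Reactants: 3 trimethyl{[4-(methoxymethoxy)phenyl]ethynyl}silane
Product: 4 1-ethynyl-4-(methoxymethoxy)benzene
Conditions: K2CO3 (cat.), MeOH, rt
Reagents that add atoms: none
Why: Methoxide-mediated protodesilylation of an alkynylsilane is fast and leaves the MOM acetal untouched.

Step 4
Reactants: 5 resorcinol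
Product: 6 3-(methoxymethoxy)phenol
Conditions: resorcinol (3 equiv), NaH (1 equiv), MOMCl (1 equiv), DMF, 0 °C
Reagents that add atoms: chloromethyl methyl ether, COCCl
Why: Mono-O-alkylation of a symmetric diphenol used in excess (Williamson-type) should favour the mono-ether, and the surplus resorcinol is removed by aqueous extraction.

Step 5
Reactants: 7 2-chloro-6-hydroxybenzoic acid
Product: 8 methyl 2-chloro-6-hydroxybenzoate
Conditions: MeI, KHCO3, DMF, rt
Reagents that add atoms: iodomethane, CI
Why: SN2 alkylation of the carboxylate avoids the slow Fischer esterification of a doubly ortho-substituted acid, and hydrogencarbonate does not deprotonate the hydrogen-bonded phenol.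

Step 6
Reactants: 8 methyl 2-chloro-6-hydroxybenzoate
Product: 9 methyl 6-chloro-3-formyl-2-hydroxybenzoate
Conditions: MgCl2, Et3N, (CH2O)n, MeCN, reflux; then 1 M HCl
Reagents that add atoms: formaldehyde (as paraformaldehyde), C=O
Why: In the Casnati–Skattebøl ortho-formylation the magnesium phenoxide delivers formaldehyde to the only free ortho position, and a second formaldehyde oxidises the benzylic alkoxide to the aldehyde by hydride transfer.

Step 7
Reactants: 9 methyl 6-chloro-3-formyl-2-hydroxybenzoate
Product: 10 methyl 6-chloro-2-hydroxy-3-(hydroxymethyl)benzoate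
Conditions: NaBH4, MeOH/THF, 0 °C
Reagents that add atoms: none
Why: Borohydride reduction at 0 °C is selective for the aldehyde over the methyl ester and the aryl chloride.

Step 8
Reactants: 10 methyl 6-chloro-2-hydroxy-3-(hydroxymethyl)benzoate
Product: 11 methyl 3-{[tert-butyl(dimethyl)silyl]oxymethyl}-6-chloro-2-hydroxybenzoate
Conditions: TBSCl (1.05 equiv), imidazole, CH2Cl2, 0 °C
Reagents that add atoms: tert-butyl(chloro)dimethylsilane, CC(C)(C)[Si](C)(C)Cl
Why: Chemoselective silylation should take the primary benzylic hydroxyl, because the phenol is flanked by two ortho substituents and hydrogen-bonded to the ester carbonyl.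

Step 9
Reactants: 11 methyl 3-{[tert-butyl(dimethyl)silyl]oxymethyl}-6-chloro-2-hydroxybenzoate
Product: 12 methyl 3-{[tert-butyl(dimethyl)silyl]oxymethyl}-6-chloro-2-{[(trifluoromethyl)sulfonyl]oxy}benzoate
Conditions: Tf2O, pyridine, CH2Cl2, −10 to 0 °C
Reagents that add atoms: trifluoromethanesulfonic anhydride, O=S(=O)(OS(=O)(=O)C(F)(F)F)C(F)(F)F
Why: O-sulfonylation of the phenol with the small, highly electrophilic anhydride tolerates the two ortho substituents, and pyridine buffers the silyl ether against triflic acid.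

Step 10
Reactants: 12 methyl 3-{[tert-butyl(dimethyl)silyl]oxymethyl}-6-chloro-2-{[(trifluoromethyl)sulfonyl]oxy}benzoate; 4 1-ethynyl-4-(methoxymethoxy)benzene
Product: 13 methyl 3-{[tert-butyl(dimethyl)silyl]oxymethyl}-6-chloro-2-{[4-(methoxymethoxy)phenyl]ethynyl}benzoate
Conditions: PdCl2(PPh3)2 (5 mol %), CuI (10 mol %), Et3N, DMF, 70 °C
Reagents that add atoms: none
Why: In this Sonogashira coupling the triflate, activated by the ortho ester, undergoes oxidative addition, whereas the aryl chloride is inert to the triphenylphosphine-ligated catalyst.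

Step 11
Reactants: 13 methyl 3-{[tert-butyl(dimethyl)silyl]oxymethyl}-6-chloro-2-{[4-(methoxymethoxy)phenyl]ethynyl}benzoate
Product: 14 3-{[tert-butyl(dimethyl)silyl]oxymethyl}-6-chloro-2-{[4-(methoxymethoxy)phenyl]ethynyl}benzoic acid
Conditions: LiOH·H2O, THF/MeOH/H2O, 60 °C; then 1 M HCl to pH 4, 0 °C
Reagents that add atoms: lithium hydroxide, [Li+].[OH-]
Why: Saponification should still proceed because one ortho group is a slim alkynyl unit, and the silyl and MOM ethers are base-stable, provided copper and palladium residues are removed first, since they would catalyse addition of the carboxylate to the alkyne.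

Step 12
Reactants: 14 3-{[tert-butyl(dimethyl)silyl]oxymethyl}-6-chloro-2-{[4-(methoxymethoxy)phenyl]ethynyl}benzoic acid; 6 3-(methoxymethoxy)phenol
Product: 15 3-(methoxymethoxy)phenyl 3-{[tert-butyl(dimethyl)silyl]oxymethyl}-6-chloro-2-{[4-(methoxymethoxy)phenyl]ethynyl}benzoate
Conditions: DCC, DMAP (0.2 equiv), CH2Cl2, 0 °C to rt
Reagents that add atoms: none
Why: Steglich esterification activates the acid as its O-acylisourea and DMAP passes the acyl group to the phenol under neutral conditions that spare the acid-labile ethers.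

Step 13
Reactants: 15 3-(methoxymethoxy)phenyl 3-{[tert-butyl(dimethyl)silyl]oxymethyl}-6-chloro-2-{[4-(methoxymethoxy)phenyl]ethynyl}benzoate
Product: 16 8-{[tert-butyl(dimethyl)silyl]oxymethyl}-3-(methoxymethoxy)-7-{[4-(methoxymethoxy)phenyl]ethynyl}-6H-benzo[c]chromen-6-one
Conditions: Pd(OAc)2 (10 mol %), PCy3·HBF4 (20 mol %), K2CO3 (2 equiv), PivOH (30 mol %), DMA, 130 °C
Reagents that add atoms: none
Why: Zerovalent palladium, formed in the flask from Pd(OAc)2 and the phosphine, should insert into the C2–Cl bond activated by the ortho ester; carboxylate-assisted concerted metalation–deprotonation of a ring D C–H ortho to the ester oxygen then gives a seven-membered diaryl palladacycle (Pd, C2, C1, C7, O, C2′, C1′), and reductive elimination forms the C2–C1′ bond. The closest known reaction type is the palladium-catalysed intramolecular direct arylation of aryl 2-halobenzoates to 6H-benzo[c]chromen-6-ones, run here under the trialkylphosphine and carbonate conditions used for aryl chlorides. The single ring formed, the six-membered pyranone, is closed by aryl–aryl bond formation across the ester tether, which requires the ester to reach its E rotamer at 130 °C. No stereocentre is created. Site selectivity on ring D is needed: C1′–H, para to the MOM ether, is unhindered, whereas C3′–H lies between the two oxygens and closure there would force the MOM ether into the bay region against C3–H of ring A. Chemoselectivity rests on the substrate: the chloride is the only carbon–halogen bond, the C6 alkyne sits on the far side of the ester and cannot be reached by the arylpalladium centre, and the two ortho substituents shield the ester from carbonate.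

Step 14
Reactants: 16 8-{[tert-butyl(dimethyl)silyl]oxymethyl}-3-(methoxymethoxy)-7-{[4-(methoxymethoxy)phenyl]ethynyl}-6H-benzo[c]chromen-6-one; 2 1-iodo-4-(methoxymethoxy)benzene
Product: 19 {3-{[tert-butyl(dimethyl)silyl]oxymethyl}-6-[2-hydroxy-4-(methoxymethoxy)phenyl]-2-{[4-(methoxymethoxy)phenyl]ethynyl}phenyl}bis[4-(methoxymethoxy)phenyl]methanol, via [4-(methoxymethoxy)phenyl]lithium 17 (not isolated), via ring-opened ketone lithium phenolate 18 (not isolated)
Conditions: 2 (4.5 equiv), tert-butyllithium (9 equiv), THF, −78 °C; then 16, −78 to 0 °C; aq. NH4Cl; Et3N-deactivated silica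
Reagents that add atoms: none
Why: Iodine–lithium exchange gives the aryllithium, whose first equivalent opens the lactone with loss of the ring D phenolate and whose second adds to the resulting diaryl ketone (double 1,2-addition of an organolithium to an ester), while the alkyne, silyl ether and MOM ethers are inert at low temperature.

Step 15
Reactants: 19 {3-{[tert-butyl(dimethyl)silyl]oxymethyl}-6-[2-hydroxy-4-(methoxymethoxy)phenyl]-2-{[4-(methoxymethoxy)phenyl]ethynyl}phenyl}bis[4-(methoxymethoxy)phenyl]methanol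
Product: 20 Selaginellin F, 4-{[6-(2,4-dihydroxyphenyl)-3-(hydroxymethyl)-2-[(4-hydroxyphenyl)ethynyl]phenyl](4-hydroxyphenyl)methylidene}cyclohexa-2,5-dien-1-one
Conditions: 3 M aq. HCl, MeOH/THF, rt to 40 °C; then NaHCO3
Reagents that add atoms: none
Why: Acid solvolysis removes the four MOM acetals and the TBS ether and ionises the tertiary triarylcarbinol to a cation stabilised by two para-oxygenated aryl groups, which should lose a phenolic proton to give the quinone methide (fuchsone-type dehydration of a 4-hydroxytrityl alcohol).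

**Compound list**

1 | 4-iodophenol | Oc1ccc(I)cc1 | starting material
2 | 1-iodo-4-(methoxymethoxy)benzene | COCOc1ccc(I)cc1 | intermediate
3 | trimethyl{[4-(methoxymethoxy)phenyl]ethynyl}silane | COCOc1ccc(C#C[Si](C)(C)C)cc1 | intermediate
4 | 1-ethynyl-4-(methoxymethoxy)benzene | COCOc1ccc(C#C)cc1 | intermediate
5 | resorcinol | Oc1cccc(O)c1 | starting material
6 | 3-(methoxymethoxy)phenol | COCOc1cccc(O)c1 | intermediate
7 | 2-chloro-6-hydroxybenzoic acid | OC(=O)c1c(O)cccc1Cl | starting material
8 | methyl 2-chloro-6-hydroxybenzoate | COC(=O)c1c(O)cccc1Cl | intermediate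
9 | methyl 6-chloro-3-formyl-2-hydroxybenzoate | COC(=O)c1c(O)c(C=O)ccc1Cl | intermediate
10 | methyl 6-chloro-2-hydroxy-3-(hydroxymethyl)benzoate | COC(=O)c1c(O)c(CO)ccc1Cl | intermediate
11 | methyl 3-{[tert-butyl(dimethyl)silyl]oxymethyl}-6-chloro-2-hydroxybenzoate | COC(=O)c1c(O)c(CO[Si](C)(C)C(C)(C)C)ccc1Cl | intermediate
12 | methyl 3-{[tert-butyl(dimethyl)silyl]oxymethyl}-6-chloro-2-{[(trifluoromethyl)sulfonyl]oxy}benzoate | COC(=O)c1c(OS(=O)(=O)C(F)(F)F)c(CO[Si](C)(C)C(C)(C)C)ccc1Cl | intermediate
13 | methyl 3-{[tert-butyl(dimethyl)silyl]oxymethyl}-6-chloro-2-{[4-(methoxymethoxy)phenyl]ethynyl}benzoate | COC(=O)c1c(Cl)ccc(CO[Si](C)(C)C(C)(C)C)c1C#Cc1ccc(OCOC)cc1 | intermediate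
14 | 3-{[tert-butyl(dimethyl)silyl]oxymethyl}-6-chloro-2-{[4-(methoxymethoxy)phenyl]ethynyl}benzoic acid | OC(=O)c1c(Cl)ccc(CO[Si](C)(C)C(C)(C)C)c1C#Cc1ccc(OCOC)cc1 | intermediate
15 | 3-(methoxymethoxy)phenyl 3-{[tert-butyl(dimethyl)silyl]oxymethyl}-6-chloro-2-{[4-(methoxymethoxy)phenyl]ethynyl}benzoate | O=C(Oc1cccc(OCOC)c1)c1c(Cl)ccc(CO[Si](C)(C)C(C)(C)C)c1C#Cc1ccc(OCOC)cc1 | intermediate (key-step precursor)
16 | 8-{[tert-butyl(dimethyl)silyl]oxymethyl}-3-(methoxymethoxy)-7-{[4-(methoxymethoxy)phenyl]ethynyl}-6H-benzo[c]chromen-6-one | O=C1Oc2cc(OCOC)ccc2-c2ccc(CO[Si](C)(C)C(C)(C)C)c(C#Cc3ccc(OCOC)cc3)c21 | intermediate (key-step product)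
17 | [4-(methoxymethoxy)phenyl]lithium | [Li]c1ccc(OCOC)cc1 | intermediate (not isolated)
18 | lithium 2-[4-{[tert-butyl(dimethyl)silyl]oxymethyl}-2-[4-(methoxymethoxy)benzoyl]-3-{[4-(methoxymethoxy)phenyl]ethynyl}phenyl]-5-(methoxymethoxy)phenolate | [Li+].[O-]c1cc(OCOC)ccc1-c1ccc(CO[Si](C)(C)C(C)(C)C)c(C#Cc2ccc(OCOC)cc2)c1C(=O)c1ccc(OCOC)cc1 | intermediate (not isolated)
19 | {3-{[tert-butyl(dimethyl)silyl]oxymethyl}-6-[2-hydroxy-4-(methoxymethoxy)phenyl]-2-{[4-(methoxymethoxy)phenyl]ethynyl}phenyl}bis[4-(methoxymethoxy)phenyl]methanol | OC(c1ccc(OCOC)cc1)(c1ccc(OCOC)cc1)c1c(-c2ccc(OCOC)cc2O)ccc(CO[Si](C)(C)C(C)(C)C)c1C#Cc1ccc(OCOC)cc1 | intermediate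
20 | Selaginellin F | O=C1C=CC(=C(c2ccc(O)cc2)c2c(-c3ccc(O)cc3O)ccc(CO)c2C#Cc2ccc(O)cc2)C=C1 | target

**Count and risks**

Total step count: 15. Longest linear sequence: 11 steps (steps 5 to 15, from 2-chloro-6-hydroxybenzoic acid 7).

Most likely to fail, step 13. Insertion of zerovalent palladium into the C–Cl bond may be slow at a temperature where carbonate cleaves the aryl ester, and palladation may occur in part at the ring D carbon between the two oxygens. The fallback gives up the tether for an intermolecular biaryl coupling; it sets out from methyl ester 13 and returns to the route at target 20. Commercial 4-bromoresorcinol is bis-protected (NaH, MOMCl, DMF) to 1-bromo-2,4-bis(methoxymethoxy)benzene F1. Bromine–lithium exchange (n-BuLi, THF, −78 °C), B(OiPr)3 and aqueous work-up should give [2,4-bis(methoxymethoxy)phenyl]boronic acid F2. Suzuki–Miyaura coupling of F2 with chloride 13 (Pd(OAc)2, SPhos, K3PO4, toluene/H2O, 90 °C) should give methyl 4-{[tert-butyl(dimethyl)silyl]oxymethyl}-2′,4′-bis(methoxymethoxy)-3-{[4-(methoxymethoxy)phenyl]ethynyl}biphenyl-2-carboxylate F3. Excess aryllithium 17, prepared as in step 14, should add twice to the ester to give {3-{[tert-butyl(dimethyl)silyl]oxymethyl}-6-[2,4-bis(methoxymethoxy)phenyl]-2-{[4-(methoxymethoxy)phenyl]ethynyl}phenyl}bis[4-(methoxymethoxy)phenyl]methanol F4. The acid treatment of step 15 then removes all five MOM groups and the silyl ether and converts F4 into 20.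

Second, step 15. The ring D 2′-hydroxyl may capture the C7 cation, closing a 6,6-diaryl-6H-benzo[c]chromene, in competition with proton loss to the quinone methide. The fallback masks that hydroxyl during ionisation and frees it last under non-ionising conditions; it sets out from carbinol 19 and returns at 20. TIPSCl, imidazole and DMAP in DMF should silylate only the phenol, giving {3-{[tert-butyl(dimethyl)silyl]oxymethyl}-6-{4-(methoxymethoxy)-2-[tri(propan-2-yl)silyloxy]phenyl}-2-{[4-(methoxymethoxy)phenyl]ethynyl}phenyl}bis[4-(methoxymethoxy)phenyl]methanol F8. HCl in MeOH/THF at rt then removes the MOM and TBS groups and dehydrates the carbinol, while the aryl TIPS ether should survive, giving 4-{[3-(hydroxymethyl)-6-{4-hydroxy-2-[tri(propan-2-yl)silyloxy]phenyl}-2-[(4-hydroxyphenyl)ethynyl]phenyl](4-hydroxyphenyl)methylidene}cyclohexa-2,5-dien-1-one F9. HF·pyridine in THF/pyridine at 0 °C cleaves the silyl ether and gives 20.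

Third, step 14. After the first addition the ring-opened phenolate ketone can reclose to the lithium salt of the cyclic hemiketal, and the doubly ortho-substituted ketone may be slow to take up the second aryl group, so the reaction may stall after one addition. The fallback adds the two aryl groups in separate operations with the phenol capped in between; it sets out from lactone 16 and returns at 20. One equivalent of 17 at −78 °C and a cold quench should give [3-{[tert-butyl(dimethyl)silyl]oxymethyl}-6-[2-hydroxy-4-(methoxymethoxy)phenyl]-2-{[4-(methoxymethoxy)phenyl]ethynyl}phenyl][4-(methoxymethoxy)phenyl]methanone F5, which equilibrates with its cyclic hemiketal. TESCl and imidazole in CH2Cl2 silylate the phenol of the open tautomer and so draw the equilibrium to [3-{[tert-butyl(dimethyl)silyl]oxymethyl}-6-{4-(methoxymethoxy)-2-[(triethylsilyl)oxy]phenyl}-2-{[4-(methoxymethoxy)phenyl]ethynyl}phenyl][4-(methoxymethoxy)phenyl]methanone F6. A fresh portion of 17 at −78 °C should add to this neutral ketone to give {3-{[tert-butyl(dimethyl)silyl]oxymethyl}-6-{4-(methoxymethoxy)-2-[(triethylsilyl)oxy]phenyl}-2-{[4-(methoxymethoxy)phenyl]ethynyl}phenyl}bis[4-(methoxymethoxy)phenyl]methanol F7. The acid treatment of step 15 removes the triethylsilyl, TBS and MOM groups and gives 20.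

Further compounds
F1 | step 13 | 1-bromo-2,4-bis(methoxymethoxy)benzene | COCOc1ccc(Br)c(OCOC)c1
F2 | step 13 | [2,4-bis(methoxymethoxy)phenyl]boronic acid | COCOc1ccc(B(O)O)c(OCOC)c1
F3 | step 13 | methyl 4-{[tert-butyl(dimethyl)silyl]oxymethyl}-2′,4′-bis(methoxymethoxy)-3-{[4-(methoxymethoxy)phenyl]ethynyl}biphenyl-2-carboxylate | COC(=O)c1c(-c2ccc(OCOC)cc2OCOC)ccc(CO[Si](C)(C)C(C)(C)C)c1C#Cc1ccc(OCOC)cc1
F4 | step 13 | {3-{[tert-butyl(dimethyl)silyl]oxymethyl}-6-[2,4-bis(methoxymethoxy)phenyl]-2-{[4-(methoxymethoxy)phenyl]ethynyl}phenyl}bis[4-(methoxymethoxy)phenyl]methanol | OC(c1ccc(OCOC)cc1)(c1ccc(OCOC)cc1)c1c(-c2ccc(OCOC)cc2OCOC)ccc(CO[Si](C)(C)C(C)(C)C)c1C#Cc1ccc(OCOC)cc1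
F5 | step 14 | [3-{[tert-butyl(dimethyl)silyl]oxymethyl}-6-[2-hydroxy-4-(methoxymethoxy)phenyl]-2-{[4-(methoxymethoxy)phenyl]ethynyl}phenyl][4-(methoxymethoxy)phenyl]methanone | Oc1cc(OCOC)ccc1-c1ccc(CO[Si](C)(C)C(C)(C)C)c(C#Cc2ccc(OCOC)cc2)c1C(=O)c1ccc(OCOC)cc1
F6 | step 14 | [3-{[tert-butyl(dimethyl)silyl]oxymethyl}-6-{4-(methoxymethoxy)-2-[(triethylsilyl)oxy]phenyl}-2-{[4-(methoxymethoxy)phenyl]ethynyl}phenyl][4-(methoxymethoxy)phenyl]methanone | CC[Si](CC)(CC)Oc1cc(OCOC)ccc1-c1ccc(CO[Si](C)(C)C(C)(C)C)c(C#Cc2ccc(OCOC)cc2)c1C(=O)c1ccc(OCOC)cc1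
F7 | step 14 | {3-{[tert-butyl(dimethyl)silyl]oxymethyl}-6-{4-(methoxymethoxy)-2-[(triethylsilyl)oxy]phenyl}-2-{[4-(methoxymethoxy)phenyl]ethynyl}phenyl}bis[4-(methoxymethoxy)phenyl]methanol | OC(c1ccc(OCOC)cc1)(c1ccc(OCOC)cc1)c1c(-c2ccc(OCOC)cc2O[Si](CC)(CC)CC)ccc(CO[Si](C)(C)C(C)(C)C)c1C#Cc1ccc(OCOC)cc1
F8 | step 15 | {3-{[tert-butyl(dimethyl)silyl]oxymethyl}-6-{4-(methoxymethoxy)-2-[tri(propan-2-yl)silyloxy]phenyl}-2-{[4-(methoxymethoxy)phenyl]ethynyl}phenyl}bis[4-(methoxymethoxy)phenyl]methanol | OC(c1ccc(OCOC)cc1)(c1ccc(OCOC)cc1)c1c(-c2ccc(OCOC)cc2O[Si](C(C)C)(C(C)C)C(C)C)ccc(CO[Si](C)(C)C(C)(C)C)c1C#Cc1ccc(OCOC)cc1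
F9 | step 15 | 4-{[3-(hydroxymethyl)-6-{4-hydroxy-2-[tri(propan-2-yl)silyloxy]phenyl}-2-[(4-hydroxyphenyl)ethynyl]phenyl](4-hydroxyphenyl)methylidene}cyclohexa-2,5-dien-1-one | O=C1C=CC(=C(c2ccc(O)cc2)c2c(-c3ccc(O)cc3O[Si](C(C)C)(C(C)C)C(C)C)ccc(CO)c2C#Cc2ccc(O)cc2)C=C1
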